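## Retrosynthetic overview

1. Numbering: lactone O1, C2 (C=O), C3 (alkylidene carbon), C4 (CHOH), C5 (CH bearing 2-methylprop-1-enyl); side chain C1' (=CH), C2', C3' (CHOH), C4' to C10' (C10' = CH2OH). TBS = tert-butyldimethylsilyl, TES = triethylsilyl.
2. Feature used: in the only ring (the γ-lactone), C2 is a single carbon held between O1 and C3. Removing it as CO (cutting C2–O1 and C2–C3) leaves an acyclic alkynol whose C5 oxygen is homopropargylic to a C3≡C1' triple bond, and syn addition across that alkyne restores the E-alkylidene.
3. The C4 oxygen stays silylated in that step. A free propargylic hydroxyl can itself take up CO at palladium (α-alkylidene-β-lactone) or ionise to an allenylpalladium (butenolide), so C5–OH is made the only hydroxyl present.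
4. C3–C4 is cut next: lithium acetylide plus (R)-α-silyloxy aldehyde, with Felkin–Anh control setting C4. The aldehyde (C5) comes from (S)-glyceraldehyde acetonide by Wittig olefination. The alkyne (C3', bond C2'–C3') comes from a geraniol-derived enal by phosphoric-acid-catalysed propargylboration.
5. Ring order: one ring, closed in the penultimate step; only global desilylation follows.

Key step: step 13

Assumption: the (R)-configured phosphoric acid is taken to direct the allenylboronate to the Re face of the geraniol-derived enal, as with aryl and alkenyl aldehydes; if the sense proves opposite, the (S)-acid is used and nothing else changes.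

## Route

Step 1
Reactants: 1 geraniol
Product: 2 (2E)-1-(tert-butyldimethylsilyloxy)-3,7-dimethylocta-2,6-diene (geranyl TBS ether)
Conditions: TBSCl, imidazole, CH2Cl2, 0 °C to rt
Reagents that add atoms: tert-butyldimethylsilyl chloride, CC(C)(C)[Si](C)(C)Cl
Why: Silyl ether protection of the primary allylic alcohol masks the C10' oxygen against the organolithium and oxidation steps ahead and touches no stereochemical element.

Step 2
Reactants: 2 geranyl TBS ether
Product: 3 (2E,6E)-8-(tert-butyldimethylsilyloxy)-2,6-dimethylocta-2,6-dien-1-ol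
Conditions: SeO2 (cat.), t-BuOOH, salicylic acid (cat.), CH2Cl2, 0 °C to rt
Reagents that add atoms: tert-butyl hydroperoxide, CC(C)(C)OO (terminal oxygen source); selenium dioxide, O=[Se]=O (catalytic oxygen carrier)
Why: The Riley allylic oxidation (ene reaction, then [2,3]-sigmatropic shift) should attack the more electron-rich terminal alkene and only its E-methyl group, which fixes the E geometry of C4'=C5'; any enal 4 from over-oxidation is carried along because step 3 converges on it.

Step 3
Reactants: 3 (2E,6E)-8-(tert-butyldimethylsilyloxy)-2,6-dimethylocta-2,6-dien-1-ol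
Product: 4 (2E,6E)-8-(tert-butyldimethylsilyloxy)-2,6-dimethylocta-2,6-dienal
Conditions: MnO2 (activated), CH2Cl2, rt
Reagents that add atoms: none
Why: Heterogeneous MnO2 oxidation is selective for allylic alcohols, stops at the aldehyde and should leave the alkene geometry and the silyl ether untouched.

Step 4
Reactants: 4 (2E,6E)-8-(tert-butyldimethylsilyloxy)-2,6-dimethylocta-2,6-dienal; 5 allenylboronic acid pinacol ester
Product: 7 (4R,5E,9E)-11-(tert-butyldimethylsilyloxy)-5,9-dimethylundeca-5,9-dien-1-yn-4-ol, via pinacol borate ester 6 (not isolated)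
Conditions: (R)-TRIP [(R)-3,3'-bis(2,4,6-triisopropylphenyl)-1,1'-binaphthalene-2,2'-diyl hydrogen phosphate] (10–20 mol %), 4 Å MS, toluene, −20 °C; aq. NaHCO3 work-up
Reagents that add atoms: none
Why: In this chiral-phosphoric-acid-catalysed propargylboration the allenylboronate reacts through a closed six-membered SE2' transition state, so only the homopropargylic alcohol forms, and the acid, hydrogen-bonded to a boronate oxygen and to the formyl hydrogen, should open the Re face of the enal and set C3' as R.

Step 5
Reactants: 7 (4R,5E,9E)-11-(tert-butyldimethylsilyloxy)-5,9-dimethylundeca-5,9-dien-1-yn-4-ol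
Product: 8 (4R,5E,9E)-4,11-bis(tert-butyldimethylsilyloxy)-5,9-dimethylundeca-5,9-dien-1-yne
Conditions: TBSCl, imidazole, DMF, rt
Reagents that add atoms: tert-butyldimethylsilyl chloride, CC(C)(C)[Si](C)(C)Cl
Why: Silyl ether protection of the secondary allylic alcohol occurs at oxygen, so C3' keeps its configuration and the terminal alkyne C–H becomes the only acidic site for step 10.

Step 6
Reactants: 9 (S)-2,2-dimethyl-1,3-dioxolane-4-carbaldehyde; 10 isopropyltriphenylphosphonium iodide
Product: 12 (R)-2,2-dimethyl-4-(2-methylprop-1-enyl)-1,3-dioxolane, via isopropylidenetriphenylphosphorane 11 (not isolated)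
Conditions: 10, n-BuLi, THF, 0 °C; then 9, −78 °C to rt
Reagents that add atoms: none
Why: The Wittig olefination with a non-stabilised ylide is fast at low temperature, so the α-alkoxy aldehyde should react before it can enolise; the stereocentre (future C5) is carried over unchanged (S becomes R by priority change only) and no E/Z question arises because the ylide carbon bears two methyl groups.

Step 7
Reactants: 12 (R)-2,2-dimethyl-4-(2-methylprop-1-enyl)-1,3-dioxolane
Product: 13 (R)-4-methylpent-3-ene-1,2-diol
Conditions: AcOH/H2O (4:1), rt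
Reagents that add atoms: none
Why: Acetal hydrolysis in weak aqueous acid cleaves only the ketal C–O bonds, so the carbinol C–O bond and its configuration are retained and the allylic position should not ionise.

Step 8
Reactants: 13 (R)-4-methylpent-3-ene-1,2-diol
Product: 14 (R)-4-methyl-1,2-bis(triethylsilyloxy)pent-3-ene
Conditions: TESCl, imidazole, CH2Cl2, 0 °C to rt
Reagents that add atoms: triethylsilyl chloride, CC[Si](Cl)(CC)CC
Why: Exhaustive silylation of both hydroxyls needs no selectivity and prepares the primary/secondary differentiation made in the next step.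

Step 9
Reactants: 14 (R)-4-methyl-1,2-bis(triethylsilyloxy)pent-3-ene
Product: 15 (R)-4-methyl-2-(triethylsilyloxy)pent-3-enal
Conditions: (COCl)2, DMSO, CH2Cl2, −78 to −40 °C; then i-Pr2NEt, −78 to 0 °C; used without storage
Reagents that add atoms: none
Why: In this Swern oxidation run directly on the silyl ether, chlorodimethylsulfonium chloride attacks the unhindered primary O–Si bond much faster than the secondary one and the alkoxysulfonium salt collapses to the aldehyde with base, while allylic 1,3-strain with the Z-methyl group holds the C5–H bond in the alkene plane and should slow enolisation.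

Step 10
Reactants: 8 (4R,5E,9E)-4,11-bis(tert-butyldimethylsilyloxy)-5,9-dimethylundeca-5,9-dien-1-yne; 15 (R)-4-methyl-2-(triethylsilyloxy)pent-3-enal
Product: 17 (4R,5S,9R,10E,14E)-9,16-bis(tert-butyldimethylsilyloxy)-4-(triethylsilyloxy)-2,10,14-trimethylhexadeca-2,10,14-trien-6-yn-5-ol (target numbering 5R,4S,3'R; 4,5-anti), via lithium acetylide 16 (not isolated)
Conditions: 8, n-BuLi, THF, −78 °C; then 15, −78 °C; AcOH quench at −78 °C
Reagents that add atoms: none
Why: 1,2-Addition of a lithium acetylide to an α-silyloxy aldehyde without a chelating metal follows the polar Felkin–Anh model (C–OSi bond perpendicular to the carbonyl, attack past hydrogen) and should give the 4,5-anti adduct with C4 = S, the cold acidic quench forestalling 1,2-silyl migration and chromatography removing any syn isomer.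

Step 11
Reactants: 17 the anti propargylic alcohol
Product: 18 (4R,5S,9R,10E,14E)-5,9,16-tris(tert-butyldimethylsilyloxy)-4-(triethylsilyloxy)-2,10,14-trimethylhexadeca-2,10,14-trien-6-yne
Conditions: TBSOTf, 2,6-lutidine, CH2Cl2, −78 to −20 °C
Reagents that add atoms: tert-butyldimethylsilyl trifluoromethanesulfonate, CC(C)(C)[Si](C)(C)OS(=O)(=O)C(F)(F)F
Why: Silylation with a silyl triflate and a hindered pyridine base caps the flanked propargylic C4 hydroxyl at low temperature without disturbing the TES ether, so C4–O and C5–O now carry silyl groups of different lability.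

Step 12
Reactants: 18 the C4-O-TBS, C5-O-TES ether
Product: 19 (4R,5S,9R,10E,14E)-5,9,16-tris(tert-butyldimethylsilyloxy)-2,10,14-trimethylhexadeca-2,10,14-trien-6-yn-4-ol (free C5–OH; TBS ethers at C4, C3' and C10')
Conditions: pyridinium p-toluenesulfonate (PPTS, cat.), MeOH/CH2Cl2, 0 °C, stopped at full TES cleavage
Reagents that add atoms: none
Why: Acid-catalysed methanolysis of silyl ethers discriminates by bulk at silicon, a triethylsilyl ether solvolysing far faster than any of the three tert-butyldimethylsilyl ethers, and acidic conditions do not induce O-to-O silyl migration.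

Step 13
Reactants: 19 the homopropargylic alcohol with free C5–OH
Product: 20 (3E,4S,5R)-4-(tert-butyldimethylsilyloxy)-3-[(3R,4E,8E)-3,10-bis(tert-butyldimethylsilyloxy)-4,8-dimethyldeca-4,8-dien-1-ylidene]-5-(2-methylprop-1-en-1-yl)oxolan-2-one
Conditions: PdCl2(PPh3)2 (10 mol %), SnCl2 (anhydrous, 10 mol %), CO (7 atm), MeCN/THF, 65 °C
Reagents that add atoms: carbon monoxide, [C-]#[O+]
Why: Divalent palladium, made labile by the SnCl3 ligand that arises when SnCl2 inserts into a Pd–Cl bond, binds CO and is attacked by the C5 hydroxyl to give an alkoxycarbonylpalladium species (C2–O1) and HCl; the tethered alkyne then inserts syn into the Pd–acyl bond (C2–C3, palladium on C1') and HCl cleaves the alkenyl–Pd bond with retention, returning the dichloride. The closest known reaction type is the palladium-catalysed cyclocarbonylation of homopropargylic alcohols to α-methylene- and α-alkylidene-γ-butyrolactones. The lactone ring closes in the 5-exo-dig mode, since a 6-endo closure by syn insertion would require a trans double bond inside a six-membered ring. No stereocentre is created and C4 and C5 are not touched; the one new stereochemical element, the C3=C1' alkene, should be E because the acyl carbon and the incoming hydrogen end on the same side, leaving the chain cis to C4. Chemoselectivity rests on C5–OH being the sole free hydroxyl, on the weak binding of the three trisubstituted alkenes to palladium, and on the absence of base, so the β-silyloxy-α-alkylidene lactone never meets eliminating conditions.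

Step 14
Reactants: 20 the tris-TBS lactone
Product: 21 (3E,4S,5R)-3-[(3R,4E,8E)-3,10-dihydroxy-4,8-dimethyldeca-4,8-dien-1-ylidene]-4-hydroxy-5-(2-methylprop-1-en-1-yl)oxolan-2-one (target)
Conditions: HF·pyridine, pyridine, THF, 0 °C to rt
Reagents that add atoms: none
Why: Fluoride-driven desilylation with pyridine-buffered HF is not basic enough to trigger elimination or retro-aldol cleavage of the β-hydroxy-α-alkylidene lactone and not acidic enough to ionise the allylic C–O bonds, so all three oxygens should be freed with every stereocentre and alkene intact.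

## Compound list

1 | geraniol | CC(C)=CCC/C(C)=C/CO | starting material
2 | geranyl TBS ether | CC(C)=CCC/C(C)=C/CO[Si](C)(C)C(C)(C)C | intermediate
3 | (2E,6E)-8-(tert-butyldimethylsilyloxy)-2,6-dimethylocta-2,6-dien-1-ol | OC/C(C)=C/CC/C(C)=C/CO[Si](C)(C)C(C)(C)C | intermediate
4 | (2E,6E)-8-(tert-butyldimethylsilyloxy)-2,6-dimethylocta-2,6-dienal | O=C/C(C)=C/CC/C(C)=C/CO[Si](C)(C)C(C)(C)C | intermediate
5 | allenylboronic acid pinacol ester | C=C=CB1OC(C)(C)C(C)(C)O1 | starting material
6 | pinacol borate ester of 7 (not isolated) | C#CC[C@@H](OB1OC(C)(C)C(C)(C)O1)/C(C)=C/CC/C(C)=C/CO[Si](C)(C)C(C)(C)C | intermediate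
7 | (4R,5E,9E)-11-(tert-butyldimethylsilyloxy)-5,9-dimethylundeca-5,9-dien-1-yn-4-ol | C#CC[C@@H](O)/C(C)=C/CC/C(C)=C/CO[Si](C)(C)C(C)(C)C | intermediate
8 | (4R,5E,9E)-4,11-bis(tert-butyldimethylsilyloxy)-5,9-dimethylundeca-5,9-dien-1-yne | C#CC[C@@H](O[Si](C)(C)C(C)(C)C)/C(C)=C/CC/C(C)=C/CO[Si](C)(C)C(C)(C)C | intermediate
9 | (S)-2,2-dimethyl-1,3-dioxolane-4-carbaldehyde | O=C[C@@H]1COC(C)(C)O1 | starting material
10 | isopropyltriphenylphosphonium iodide | CC(C)[P+](c1ccccc1)(c1ccccc1)c1ccccc1.[I-] | starting material
11 | isopropylidenetriphenylphosphorane (not isolated) | CC(C)=P(c1ccccc1)(c1ccccc1)c1ccccc1 | intermediate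
12 | (R)-2,2-dimethyl-4-(2-methylprop-1-enyl)-1,3-dioxolane | CC(C)=C[C@@H]1COC(C)(C)O1 | intermediate
13 | (R)-4-methylpent-3-ene-1,2-diol | CC(C)=C[C@@H](O)CO | intermediate
14 | (R)-4-methyl-1,2-bis(triethylsilyloxy)pent-3-ene | CC(C)=C[C@@H](O[Si](CC)(CC)CC)CO[Si](CC)(CC)CC | intermediate
15 | (R)-4-methyl-2-(triethylsilyloxy)pent-3-enal | CC(C)=C[C@@H](O[Si](CC)(CC)CC)C=O | intermediate
16 | lithium acetylide of 8 (not isolated) | [Li]C#CC[C@@H](O[Si](C)(C)C(C)(C)C)/C(C)=C/CC/C(C)=C/CO[Si](C)(C)C(C)(C)C | intermediate
17 | (4R,5S,9R,10E,14E)-9,16-bis(tert-butyldimethylsilyloxy)-4-(triethylsilyloxy)-2,10,14-trimethylhexadeca-2,10,14-trien-6-yn-5-ol | CC(C)=C[C@@H](O[Si](CC)(CC)CC)[C@@H](O)C#CC[C@@H](O[Si](C)(C)C(C)(C)C)/C(C)=C/CC/C(C)=C/CO[Si](C)(C)C(C)(C)C | intermediate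
18 | (4R,5S,9R,10E,14E)-5,9,16-tris(tert-butyldimethylsilyloxy)-4-(triethylsilyloxy)-2,10,14-trimethylhexadeca-2,10,14-trien-6-yne | CC(C)=C[C@@H](O[Si](CC)(CC)CC)[C@@H](O[Si](C)(C)C(C)(C)C)C#CC[C@@H](O[Si](C)(C)C(C)(C)C)/C(C)=C/CC/C(C)=C/CO[Si](C)(C)C(C)(C)C | intermediate
19 | (4R,5S,9R,10E,14E)-5,9,16-tris(tert-butyldimethylsilyloxy)-2,10,14-trimethylhexadeca-2,10,14-trien-6-yn-4-ol (key-step precursor) | CC(C)=C[C@@H](O)[C@@H](O[Si](C)(C)C(C)(C)C)C#CC[C@@H](O[Si](C)(C)C(C)(C)C)/C(C)=C/CC/C(C)=C/CO[Si](C)(C)C(C)(C)C | intermediate
20 | 4,3',10'-tris-O-TBS target, (3E,4S,5R,3'R) (key-step product) | CC(C)=C[C@H]1OC(=O)/C(=C/C[C@@H](O[Si](C)(C)C(C)(C)C)/C(C)=C/CC/C(C)=C/CO[Si](C)(C)C(C)(C)C)[C@@H]1O[Si](C)(C)C(C)(C)C | intermediate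
21 | (3E,4S,5R)-3-[(3R,4E,8E)-3,10-dihydroxy-4,8-dimethyldeca-4,8-dien-1-ylidene]-4-hydroxy-5-(2-methylprop-1-en-1-yl)oxolan-2-one | CC(C)=C[C@H]1OC(=O)/C(=C/C[C@@H](O)/C(C)=C/CC/C(C)=C/CO)[C@@H]1O | target

## Step count

Total step count: 14.
Longest linear sequence: 10 steps (steps 1–5, then 10–14, from geraniol). The aldehyde branch (steps 6–9) joins at step 10.

## Steps most likely to fail

**Step 13.** Migratory insertion of a disubstituted alkyne flanked by a branched silyloxy carbon may be slow. Slow insertion would leave time for acid- or palladium-induced ionisation of the allylic C5 hydroxyl, or for silyl loss through the HCl carried by the cycle. The fallback sets out from 19 and returns at 20, and it separates C–H formation from CO uptake.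
- Syn hydrostannation (Bu3SnH, PdCl2(PPh3)2 cat., THF, 0 °C) should place tin on C3, next to the oxygenated C4, and hydrogen on C1', giving the (E)-C3-tributylstannyl alkene F1.
- Iododestannylation with retention (I2, CH2Cl2, −78 to 0 °C) gives the (E)-C3-iodoalkene F2.
- Oxidative addition of zerovalent palladium, CO insertion and capture by the C5 hydroxyl (Pd(PPh3)4 cat., CO 1 atm, Et3N, THF/MeCN, 50 °C; carbonylative lactonisation of a halo alcohol) closes the same ring with the same E geometry.

**Step 10.** Facial selectivity of the acetylide addition may be poor, because substrate control by one α-silyloxy group can be modest. The fallback sets out from 17, whatever its purity at C4, and returns at 17, replacing substrate control by reagent control.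
- Oxidation with Dess–Martin periodinane/NaHCO3 in CH2Cl2 gives the α-silyloxy ynone F3.
- Noyori asymmetric transfer hydrogenation (RuCl(p-cymene)[(R,R)-TsDPEN], i-PrOH, rt, no added base) should deliver hydride to the face that gives C4 = S.
- The (R,R) ligand is chosen because here the alkynyl group ranks below the oxygenated alkyl group, which reverses the descriptor with respect to simple alkynyl methyl ketones.

**Step 9.** Three things may go wrong: erosion of configuration at C5, drift of the alkene into conjugation while the amine base is present, and incomplete primary/secondary discrimination by the sulfonium reagent. The fallback sets out from 14 and returns at 15, and it uncouples desilylation from oxidation.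
- Selective methanolysis of the primary silyl ether (PPTS cat., MeOH/CH2Cl2, −20 °C) gives (R)-4-methyl-2-(triethylsilyloxy)pent-3-en-1-ol F4.
- Amine-free oxidation follows with Dess–Martin periodinane/NaHCO3 in CH2Cl2 at 0 °C, and the aldehyde is taken directly into step 10.

## Further compounds

F1 | step 13 | (4R,5R,6E,9R,10E,14E)-5,9,16-tris(tert-butyldimethylsilyloxy)-2,10,14-trimethyl-6-(tributylstannyl)hexadeca-2,6,10,14-tetraen-4-ol (spatial arrangement at all three stereocentres as in 19; the C5 descriptor changes by priority only) | CC(C)=C[C@@H](O)[C@@H](O[Si](C)(C)C(C)(C)C)/C(=C\C[C@@H](O[Si](C)(C)C(C)(C)C)/C(C)=C/CC/C(C)=C/CO[Si](C)(C)C(C)(C)C)[Sn](CCCC)(CCCC)CCCC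
F2 | step 13 | (4R,5R,6E,9R,10E,14E)-5,9,16-tris(tert-butyldimethylsilyloxy)-6-iodo-2,10,14-trimethylhexadeca-2,6,10,14-tetraen-4-ol | CC(C)=C[C@@H](O)[C@@H](O[Si](C)(C)C(C)(C)C)/C(I)=C\C[C@@H](O[Si](C)(C)C(C)(C)C)/C(C)=C/CC/C(C)=C/CO[Si](C)(C)C(C)(C)C
F3 | step 10 | (4R,9R,10E,14E)-9,16-bis(tert-butyldimethylsilyloxy)-4-(triethylsilyloxy)-2,10,14-trimethylhexadeca-2,10,14-trien-6-yn-5-one | CC(C)=C[C@@H](O[Si](CC)(CC)CC)C(=O)C#CC[C@@H](O[Si](C)(C)C(C)(C)C)/C(C)=C/CC/C(C)=C/CO[Si](C)(C)C(C)(C)C
F4 | step 9 | (R)-4-methyl-2-(triethylsilyloxy)pent-3-en-1-ol | CC(C)=C[C@@H](O[Si](CC)(CC)CC)CO
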